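The numbers in the tables stem from a simulated flask on assumed constants; the scatter is artificial.

Read the five flasks at 2.5 h and again at 50 h, and compare them by the percent of substrate charged that has become product.

| flask | substrate | coupling partner | free catalyst | temperature | remark | time |
|---|---|---|---|---|---|---|
| Sunday's | 0.22 M | 1.05 equiv | 1 mol% | −20 °C | run made earlier |  |
| amber | 0.060 M | 1.05 equiv | 1 mol% | −5 °C |  | 50 h |
| grey | 0.060 M | 1.60 equiv | 1 mol% | −20 °C |  | 50 h |
| blue | 0.20 M | 0.530 equiv | 0.3 mol% | 20 °C |  | 50 h |
| red | 0.20 M | 1.05 equiv | 1 mol% | −20 °C |  | 50 h |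
| teal | 0.20 M | 1.05 equiv | 0.6 mol% | −20 °C |  | 50 h |

Sunday's run (percent of the substrate charged)

| time / h | product / % | substrate / % |
|---|---|---|
| 0.833 | 7.0 | 90.4 |
| 1.33 | 13.9 | 87.8 |
| 2.00 | 19.1 | 79.2 |
| 4.00 | 33.4 | 64.0 |
| 6.00 | 48.8 | 50.6 |
| 10.0 | 72.9 | 30.5 |

(readings scatter by 1 percentage point)

1. the flasks by amount of product, in percent of the substrate charged, highest first, at 50 h (amber / grey / blue / red / teal)
2. the same order at 2.5 h (amber / grey / blue / red / teal)
3. the amount of product, in percent of the substrate charged of the flask you put first, at 50 h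
4. the amount of product, in percent of the substrate charged of the flask you put last, at 50 h

- the earlier runs do not show what temperature does; that part of a forecast is a guess
- no earlier run changes the charge of free catalyst; that part of a forecast is a guess

Take from Sunday's run how its rate answers to concentration: up to 4.00 h it turned 0.0835 h⁻¹ of the charge, with substrate averaging 82.0%, and from there to 10.0 h it turned 0.0658 h⁻¹, which is slower, with substrate averaging 47.2%. The ratio of the logarithms of these two changes reads 0.431, a reading that carries the scatter; call it the apparent order, the power to which the rate at a fixed loading follows [substrate], with coupling partner falling alongside. Raise the ratio of grey's 0.060 M to red's 0.20 M to this power and reckon grey at 0.595 of red's rate, setting aside grey's extra coupling partner, which Sunday's run does not measure; this reckoning therefore puts grey behind red. The forecast parts from it at 50 h: it read “near-saturated, roughly zero-order kinetics” and gave grey > amber > red > teal > blue at 50 h, with 99% first and 52% last, and blue > amber > red > grey > teal at 2.5 h.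

The flasks give red > teal > grey > amber > blue at 50 h, with 99.1% first and 53.0% last, and blue > red > amber > teal > grey at 2.5 h.

    substrate + free catalyst ⇌ catalyst intermediate A (K = 15.0 L mol⁻¹, k = 5.20 L mol⁻¹ min⁻¹, Ea = 55.0 kJ mol⁻¹, ΔH = −36.0 kJ mol⁻¹)
    coupling partner + catalyst intermediate A → catalyst intermediate B (k = 3.50 L mol⁻¹ min⁻¹, Ea = 45.0 kJ mol⁻¹)
    catalyst intermediate B ⇌ by-product + catalyst intermediate C (K = 0.610 M, k = 0.760 min⁻¹, Ea = 72.0 kJ mol⁻¹, ΔH = −46.0 kJ mol⁻¹)
    catalyst intermediate C → catalyst intermediate D (k = 0.780 min⁻¹, Ea = 72.0 kJ mol⁻¹)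
    catalyst intermediate D → free catalyst + product (k = 1.10 min⁻¹, Ea = 74.0 kJ mol⁻¹)
    (constants at −20 °C)

Grey holds 91.8% at 50.0 h against red's 99.1%, and at 2.50 h its 10.7% is 0.492 of red's 21.9%, lower than the reckoned 0.595. The equilibrium constant of the first step times the starting [substrate] is 3.0 in red and 0.900 in grey. Put the same factor on amber, which shares grey's 0.060 M: red's reading times 0.595 gives 13.0%, and amber at −5 °C reads 19.3% at 2.50 h, a ratio of 1.48.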